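**Plan**

1. Locants: ring A is the dihydrobenzofuran carrying the styryl group (O1, C2, C3, C3a–C7a); ring B is the second dihydrobenzofuran (primed locants). Retrosynthetic cuts, in order: the eight O–CH3 bonds; the C2–C3 and C2'–C3' bonds of both dihydrofuran rings in one operation; the two aryl–C(carbinol) bonds; the two ArO–CH2Ar bonds; the aryl–vinyl bond.
2. Enabling feature: in each dihydrofuran ring C3 is a diarylmethine carbon and C2–H sits on an ether oxygen ortho to it (C3–C3a–C7a–O1–C2), so a diaryl rhodium carbene at C3 lies 1,5 to a benzylic ether C–H. Both benzo rings carry oxygen at both positions ortho to C3a (C4 and C7a), so one symmetric building block, 4-bromo-2,6-dimethoxybenzaldehyde (1), serves for both.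
3. Forward order: mono-demethylation of 1; two different benzylations; Heck reaction on one aldehyde and Grignard addition on the other; aryllithium/aldehyde union; bis-ketone; bis-hydrazone; twofold C–H insertion closing ring B (C2'–C3') and ring A (C2–C3) together; global demethylation.
4. Stereochemistry: C3 and C3' (both R) come from the chiral dirhodium carboxylate catalyst in the twofold insertion. C2 and C2' form cis and are turned to trans (R) in the last step by acid-mediated equilibration against the fixed C3/C3'. The E-alkene comes from the Heck reaction.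

Key step: step 9

Assumption: Rh2(R-PTAD)4, dirhodium tetrakis[(R)-(1-adamantyl)(phthalimido)acetate], is taken to deliver hydrogen to the face of each carbene carbon that gives the 3R configuration; if the sense proves opposite, Rh2(S-PTAD)4 is used with nothing else changed.

**Route**

Step 1
Reactants: 1 4-bromo-2,6-dimethoxybenzaldehyde
Product: 2 4-bromo-2-hydroxy-6-methoxybenzaldehyde
Conditions: BCl3 (1.2 equiv), CH2Cl2, −78 → 0 °C; then H2O
Reagents that add atoms: none
Why: Chelation-directed mono-demethylation ortho to a formyl group, in which boron bridges the carbonyl and one methoxy oxygen, chloride removes that methyl, and the resulting boron chelate deactivates the second methoxy group (the ring is symmetric, so either one may react).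

Step 2
Reactants: 2 4-bromo-2-hydroxy-6-methoxybenzaldehyde; 3 4-methoxybenzyl chloride
Product: 4 4-bromo-2-methoxy-6-[(4-methoxybenzyl)oxy]benzaldehyde
Conditions: K2CO3, KI (cat.), DMF, 60 °C
Reagents that add atoms: none
Why: Williamson etherification of an acidic salicylaldehyde-type phenol with a reactive benzylic chloride.

Step 3
Reactants: 4 4-bromo-2-methoxy-6-[(4-methoxybenzyl)oxy]benzaldehyde; 5 4-methoxystyrene
Product: 6 2-methoxy-6-[(4-methoxybenzyl)oxy]-4-[(E)-2-(4-methoxyphenyl)ethenyl]benzaldehyde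
Conditions: Pd(OAc)2 (5 mol %), P(o-tol)3 (10 mol %), NaOAc, DMA, 110 °C
Reagents that add atoms: none
Why: Mizoroki–Heck reaction of an aryl bromide activated by the para formyl group, where syn insertion and syn β-hydride elimination should give the E-stilbene.

Step 4
Reactants: 2 4-bromo-2-hydroxy-6-methoxybenzaldehyde; 7 2,4-dimethoxybenzyl alcohol
Product: 8 4-bromo-2-[(2,4-dimethoxybenzyl)oxy]-6-methoxybenzaldehyde
Conditions: PPh3, DIAD, THF, 0 °C → rt
Reagents that add atoms: none
Why: Mitsunobu etherification of the acidic phenol with a primary benzylic alcohol, which avoids the unstable 2,4-dimethoxybenzyl halides.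

Step 5
Reactants: 8 4-bromo-2-[(2,4-dimethoxybenzyl)oxy]-6-methoxybenzaldehyde; 9 3,5-dimethoxyphenylmagnesium chloride (THF solution)
Product: 10 rac-{4-bromo-2-[(2,4-dimethoxybenzyl)oxy]-6-methoxyphenyl}(3,5-dimethoxyphenyl)methanol
Conditions: THF, −20 → 0 °C; then aq. NH4Cl
Reagents that add atoms: none
Why: Grignard 1,2-addition to the aldehyde, with the aryl bromide inert to the arylmagnesium reagent at this temperature; the carbinol centre is oxidised later, so its configuration does not matter.

Step 6
Reactants: 10 rac-{4-bromo-2-[(2,4-dimethoxybenzyl)oxy]-6-methoxyphenyl}(3,5-dimethoxyphenyl)methanol; 6 2-methoxy-6-[(4-methoxybenzyl)oxy]-4-[(E)-2-(4-methoxyphenyl)ethenyl]benzaldehyde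
Product: 12 {3-[(2,4-dimethoxybenzyl)oxy]-4-[(3,5-dimethoxyphenyl)(hydroxy)methyl]-5-methoxyphenyl}{2-methoxy-6-[(4-methoxybenzyl)oxy]-4-[(E)-2-(4-methoxyphenyl)ethenyl]phenyl}methanol (diastereomer mixture), via aryllithium lithium alkoxide 11 (not isolated)
Conditions: n-BuLi (2.05 equiv), THF, −78 °C; then 6, −78 → −20 °C; then aq. NH4Cl
Reagents that add atoms: n-butyllithium, [Li]CCCC (supplies only the lithium atoms of 11; nothing from it remains in 12)
Why: The first equivalent of n-BuLi deprotonates the carbinol and the second effects fast bromine–lithium exchange, after which the aryllithium undergoes 1,2-addition to the aldehyde; both carbinol centres are oxidised in the next step.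

Step 7
Reactants: 12 the diol from step 6
Product: 13 {4-(3,5-dimethoxybenzoyl)-3-[(2,4-dimethoxybenzyl)oxy]-5-methoxyphenyl}{2-methoxy-6-[(4-methoxybenzyl)oxy]-4-[(E)-2-(4-methoxyphenyl)ethenyl]phenyl}methanone
Conditions: DMP (2.6 equiv), pyridine, CH2Cl2, 0 °C → rt
Reagents that add atoms: none
Why: Dess–Martin oxidation of two doubly benzylic secondary alcohols under buffered, non-acidic conditions that should spare the benzyl ethers and the stilbene.

Step 8
Reactants: 13 the bis-ketone from step 7
Product: 14 bis(hydrazone) of 13 (both C=O replaced by C=N–NH2; mixture of C=N isomers)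
Conditions: N2H4·H2O (excess), AcOH (cat.), n-BuOH, 110 °C, degassed, Ar
Reagents that add atoms: hydrazine, NN (used as the monohydrate)
Why: Acid-catalysed condensation of hydrazine with non-enolisable diaryl ketones, with excess hydrazine to suppress azine formation and exclusion of air to prevent diimide reduction of the stilbene.

Step 9
Reactants: 14 bis(hydrazone) of 13
Product: 16 (2S,3R)-3-[(2S,3R)-2-(2,4-dimethoxyphenyl)-3-(3,5-dimethoxyphenyl)-4-methoxy-2,3-dihydro-1-benzofuran-6-yl]-4-methoxy-2-(4-methoxyphenyl)-6-[(E)-2-(4-methoxyphenyl)ethenyl]-2,3-dihydro-1-benzofuran (cis in both rings), via bis(diazo) compound 15 (not isolated)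
Conditions: MnO2 (activated, 10 equiv), CH2Cl2, 0 °C → rt, filter through Celite; filtrate added over 2 h to Rh2(R-PTAD)4 (2 mol %), CH2Cl2, −20 °C → rt
Reagents that add atoms: none
Why: MnO2 dehydrogenates both C=N–NH2 groups to diaryldiazomethanes, and the dirhodium tetracarboxylate expels N2 from each to give a donor/donor rhodium carbene whose carbon lies 1,5 to a benzylic O–CH2–Ar hydrogen through C3a, C7a and the ether oxygen; hydride-like transfer of that hydrogen to the carbene carbon and collapse of the resulting ion pair form the C2'–C3' bond of ring B and, in the same way, the C2–C3 bond of ring A. The closest known reaction type is the enantioselective intramolecular C–H insertion of diaryl rhodium carbenes into benzyl aryl ethers, which gives cis-2,3-diaryl-2,3-dihydrobenzofurans; here it is run at two sites of one molecule. Each of the two rings closes as a five-membered ring by formal 1,5 C–H insertion, the carbene carbon becoming C3 and the former benzylic CH2 becoming C2. C3 and C3' should be set as R by the chiral carboxylate ligands, which decide the face of each carbene carbon that accepts the hydrogen, while C2 and C2' arise cis to them (S) from the compact insertion transition state and are corrected in step 10, so only the facial selectivity at the carbene carbons has to be high. The step needs insertion into the benzylic C–H in preference to the C–H bonds of the second ortho OCH3 group, to cyclopropanation of the stilbene and to azine formation; the first is secured by the far greater hydride-donor ability of a C–H flanked by oxygen and a methoxy-substituted aryl group, the others by the five-membered intramolecular geometry, the trans-1,2-disubstituted alkene and slow addition at high dilution. Because the catalyst acts independently at two remote sites, a wrong-sense event at one site should give a separable diastereomer and not the enantiomer.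

Step 10
Reactants: 16 the cis,cis octamethyl ether from step 9
Product: 17 (2R,3R)-3-[(2R,3R)-2-(2,4-dihydroxyphenyl)-3-(3,5-dihydroxyphenyl)-4-hydroxy-2,3-dihydro-1-benzofuran-6-yl]-2-(4-hydroxyphenyl)-6-[(E)-2-(4-hydroxyphenyl)ethenyl]-2,3-dihydro-1-benzofuran-4-ol
Conditions: BBr3 (16 equiv), CH2Cl2, −78 → 0 °C; then H2O
Reagents that add atoms: none
Why: Lewis acid cleavage of all eight aryl methyl ethers by bromide attack on the boron-activated methyl groups, while the same acid reversibly ionises the C2–O1 and C2'–O1' bonds to oxybenzyl cations that should re-close to the thermodynamically preferred 2,3-trans rings without touching C3 or C3', as is known for cis-2-(4-methoxyphenyl)-3-aryl-2,3-dihydrobenzofurans.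

**Compound list**

1 | 4-bromo-2,6-dimethoxybenzaldehyde | O=Cc1c(OC)cc(Br)cc1OC | starting material
2 | 4-bromo-2-hydroxy-6-methoxybenzaldehyde | O=Cc1c(O)cc(Br)cc1OC | intermediate
3 | 4-methoxybenzyl chloride | COc1ccc(CCl)cc1 | starting material
4 | 4-bromo-2-methoxy-6-[(4-methoxybenzyl)oxy]benzaldehyde | O=Cc1c(OC)cc(Br)cc1OCc1ccc(OC)cc1 | intermediate
5 | 4-methoxystyrene | C=Cc1ccc(OC)cc1 | starting material
6 | 2-methoxy-6-[(4-methoxybenzyl)oxy]-4-[(E)-2-(4-methoxyphenyl)ethenyl]benzaldehyde | O=Cc1c(OC)cc(/C=C/c2ccc(OC)cc2)cc1OCc1ccc(OC)cc1 | intermediate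
7 | 2,4-dimethoxybenzyl alcohol | COc1ccc(CO)c(OC)c1 | starting material
8 | 4-bromo-2-[(2,4-dimethoxybenzyl)oxy]-6-methoxybenzaldehyde | O=Cc1c(OC)cc(Br)cc1OCc1ccc(OC)cc1OC | intermediate
9 | 3,5-dimethoxyphenylmagnesium chloride | COc1cc(OC)cc([Mg]Cl)c1 | starting material
10 | rac-{4-bromo-2-[(2,4-dimethoxybenzyl)oxy]-6-methoxyphenyl}(3,5-dimethoxyphenyl)methanol | OC(c1cc(OC)cc(OC)c1)c1c(OC)cc(Br)cc1OCc1ccc(OC)cc1OC | intermediate
11 | lithium alkoxide of 10 with Br replaced by Li (O,C-dilithio species) | [Li]OC(c1cc(OC)cc(OC)c1)c1c(OC)cc([Li])cc1OCc1ccc(OC)cc1OC | intermediate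
12 | {3-[(2,4-dimethoxybenzyl)oxy]-4-[(3,5-dimethoxyphenyl)(hydroxy)methyl]-5-methoxyphenyl}{2-methoxy-6-[(4-methoxybenzyl)oxy]-4-[(E)-2-(4-methoxyphenyl)ethenyl]phenyl}methanol (diastereomer mixture) | OC(c1cc(OC)cc(OC)c1)c1c(OC)cc(C(O)c2c(OC)cc(/C=C/c3ccc(OC)cc3)cc2OCc2ccc(OC)cc2)cc1OCc1ccc(OC)cc1OC | intermediate
13 | {4-(3,5-dimethoxybenzoyl)-3-[(2,4-dimethoxybenzyl)oxy]-5-methoxyphenyl}{2-methoxy-6-[(4-methoxybenzyl)oxy]-4-[(E)-2-(4-methoxyphenyl)ethenyl]phenyl}methanone | O=C(c1cc(OC)cc(OC)c1)c1c(OC)cc(C(=O)c2c(OC)cc(/C=C/c3ccc(OC)cc3)cc2OCc2ccc(OC)cc2)cc1OCc1ccc(OC)cc1OC | intermediate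
14 | bis(hydrazone) of 13 (mixture of C=N isomers) | NN=C(c1cc(OC)cc(OC)c1)c1c(OC)cc(C(=NN)c2c(OC)cc(/C=C/c3ccc(OC)cc3)cc2OCc2ccc(OC)cc2)cc1OCc1ccc(OC)cc1OC | intermediate
15 | bis(diazo) compound derived from 14 | [N-]=[N+]=C(c1cc(OC)cc(OC)c1)c1c(OC)cc(C(=[N+]=[N-])c2c(OC)cc(/C=C/c3ccc(OC)cc3)cc2OCc2ccc(OC)cc2)cc1OCc1ccc(OC)cc1OC | intermediate
16 | (2S,3R)-3-[(2S,3R)-2-(2,4-dimethoxyphenyl)-3-(3,5-dimethoxyphenyl)-4-methoxy-2,3-dihydro-1-benzofuran-6-yl]-4-methoxy-2-(4-methoxyphenyl)-6-[(E)-2-(4-methoxyphenyl)ethenyl]-2,3-dihydro-1-benzofuran (cis,cis) | COc1ccc(/C=C/c2cc(OC)c3c(c2)O[C@H](c2ccc(OC)cc2)[C@@H]3c2cc(OC)c3c(c2)O[C@H](c2ccc(OC)cc2OC)[C@@H]3c2cc(OC)cc(OC)c2)cc1 | intermediate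
17 | (2R,3R)-3-[(2R,3R)-2-(2,4-dihydroxyphenyl)-3-(3,5-dihydroxyphenyl)-4-hydroxy-2,3-dihydro-1-benzofuran-6-yl]-2-(4-hydroxyphenyl)-6-[(E)-2-(4-hydroxyphenyl)ethenyl]-2,3-dihydro-1-benzofuran-4-ol | Oc1ccc(/C=C/c2cc(O)c3c(c2)O[C@@H](c2ccc(O)cc2)[C@@H]3c2cc(O)c3c(c2)O[C@@H](c2ccc(O)cc2O)[C@@H]3c2cc(O)cc(O)c2)cc1 | target

**Step count**

Total steps: 10. Longest linear sequence: 8 steps (steps 1, 4, 5, 6, 7, 8, 9, 10; the branch through steps 2 and 3 is equally long).

**Steps most likely to fail**

Step 9. The process at risk is loss of one of the two carbenes before it inserts, by azine formation or by fragmentation of the ion pair at the very electron-rich 2,4-dimethoxybenzyl site, together with erosion of facial selectivity at carbene carbons flanked by two ortho oxygen substituents. The fallback builds the rings one at a time, beginning on the bromoarene substrate closest to precedent; it sets out from 10 and returns at 16. Carbinol 10 is oxidised (DMP, pyridine, CH2Cl2) to the bromo ketone F1, condensed with N2H4·H2O to the hydrazone F2, dehydrogenated with MnO2 to the diazo compound F3 (not isolated) and cyclised with Rh2(R-PTAD)4 to the cis-6-bromodihydrobenzofuran F4. Its enantiomeric purity can be checked and, if needed, raised by crystallisation before the second ring is built. Bromine–lithium exchange (n-BuLi, THF, −78 °C) gives the aryllithium F5 (not isolated), which adds to aldehyde 6 to give the carbinol F6. DMP oxidation gives the ketone F7, hydrazine the hydrazone F8 and MnO2 the diazo compound F9 (not isolated); a second rhodium-catalysed insertion, with the catalyst chosen for this site alone, gives 16.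

Step 8. The process at risk is incomplete condensation at carbonyl groups shielded by two ortho alkoxy groups; prolonged heating with hydrazine then invites diimide reduction of the alkene. The fallback activates the carbonyl groups as thiocarbonyl groups; it sets out from 13 and returns at 14. Thionation with Lawesson's reagent (toluene, 90 °C) gives the bis(thioketone) F10, and hindered diaryl thioketones exchange sulfur for N–NH2 with N2H4·H2O in THF–EtOH at room temperature, which should give 14.

Step 10. The process at risk is acid-induced decomposition before all eight ethers are cleaved: ring opening followed by intermolecular Friedel–Crafts capture, or oligomerisation of the stilbene. The fallback separates epimerisation from deprotection and removes the methyl groups without a strong Lewis acid; it sets out from 16 and returns at 17. Catalytic TFA in CH2Cl2 at 0 °C should equilibrate both rings to the all-trans octamethyl ether F11. Exhaustive demethylation with excess MeMgI (solvent-free melt, 160 °C; then aq. NH4Cl), the classical method for acid-sensitive resorcinol and stilbene methyl ethers, should then give 17.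

**Further compounds**

F1 | step 9 | {4-bromo-2-[(2,4-dimethoxybenzyl)oxy]-6-methoxyphenyl}(3,5-dimethoxyphenyl)methanone | O=C(c1cc(OC)cc(OC)c1)c1c(OC)cc(Br)cc1OCc1ccc(OC)cc1OC
F2 | step 9 | hydrazone of F1 | NN=C(c1cc(OC)cc(OC)c1)c1c(OC)cc(Br)cc1OCc1ccc(OC)cc1OC
F3 | step 9 | diazo compound derived from F2 | [N-]=[N+]=C(c1cc(OC)cc(OC)c1)c1c(OC)cc(Br)cc1OCc1ccc(OC)cc1OC
F4 | step 9 | (2S,3R)-6-bromo-2-(2,4-dimethoxyphenyl)-3-(3,5-dimethoxyphenyl)-4-methoxy-2,3-dihydro-1-benzofuran (cis) | Brc1cc(OC)c2c(c1)O[C@H](c1ccc(OC)cc1OC)[C@@H]2c1cc(OC)cc(OC)c1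
F5 | step 9 | 6-lithio analogue of F4 | [Li]c1cc(OC)c2c(c1)O[C@H](c1ccc(OC)cc1OC)[C@@H]2c1cc(OC)cc(OC)c1
F6 | step 9 | [(2S,3R)-2-(2,4-dimethoxyphenyl)-3-(3,5-dimethoxyphenyl)-4-methoxy-2,3-dihydro-1-benzofuran-6-yl]{2-methoxy-6-[(4-methoxybenzyl)oxy]-4-[(E)-2-(4-methoxyphenyl)ethenyl]phenyl}methanol (epimer mixture at the carbinol) | OC(c1c(OC)cc(/C=C/c2ccc(OC)cc2)cc1OCc1ccc(OC)cc1)c1cc(OC)c2c(c1)O[C@H](c1ccc(OC)cc1OC)[C@@H]2c1cc(OC)cc(OC)c1
F7 | step 9 | ketone from oxidation of F6 | O=C(c1c(OC)cc(/C=C/c2ccc(OC)cc2)cc1OCc1ccc(OC)cc1)c1cc(OC)c2c(c1)O[C@H](c1ccc(OC)cc1OC)[C@@H]2c1cc(OC)cc(OC)c1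
F8 | step 9 | hydrazone of F7 | NN=C(c1c(OC)cc(/C=C/c2ccc(OC)cc2)cc1OCc1ccc(OC)cc1)c1cc(OC)c2c(c1)O[C@H](c1ccc(OC)cc1OC)[C@@H]2c1cc(OC)cc(OC)c1
F9 | step 9 | diazo compound derived from F8 | [N-]=[N+]=C(c1c(OC)cc(/C=C/c2ccc(OC)cc2)cc1OCc1ccc(OC)cc1)c1cc(OC)c2c(c1)O[C@H](c1ccc(OC)cc1OC)[C@@H]2c1cc(OC)cc(OC)c1
F10 | step 8 | bis(thioketone) analogue of 13 (both C=O replaced by C=S) | S=C(c1cc(OC)cc(OC)c1)c1c(OC)cc(C(=S)c2c(OC)cc(/C=C/c3ccc(OC)cc3)cc2OCc2ccc(OC)cc2)cc1OCc1ccc(OC)cc1OC
F11 | step 10 | (2R,3R)-3-[(2R,3R)-2-(2,4-dimethoxyphenyl)-3-(3,5-dimethoxyphenyl)-4-methoxy-2,3-dihydro-1-benzofuran-6-yl]-4-methoxy-2-(4-methoxyphenyl)-6-[(E)-2-(4-methoxyphenyl)ethenyl]-2,3-dihydro-1-benzofuran (trans,trans) | COc1ccc(/C=C/c2cc(OC)c3c(c2)O[C@@H](c2ccc(OC)cc2)[C@@H]3c2cc(OC)c3c(c2)O[C@@H](c2ccc(OC)cc2OC)[C@@H]3c2cc(OC)cc(OC)c2)cc1
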